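The pitfall in this flask is to read c(J.Q) off the Q that stands at the end.

D 0.033 M; Q 4.00 equiv; time 80 min

    D ⇌ J, rate k1*(cs1 - [J]) while solid is left; crystals form when [J] > cs1 (cs1 = 13 mM, k1 = 2.2 min⁻¹)
    J + Q → J.Q (k2 = 0.52 M⁻¹ min⁻¹)
    J + J.Q → J.J.Q (k3 = 5.1 M⁻¹ min⁻¹)
    X ⇌ J.Q, rate k4*(cs4 - [J.Q]) while solid is left; crystals form when [J.Q] > cs4 (cs4 = 12 mM, k4 = 2.3 min⁻¹)
    Q → G (k5 = 1.2 × 10⁻⁴ min⁻¹)
    2 Q → Q2 (k6 = 0.21 M⁻¹ min⁻¹)

- a species is counted by the D in it: one J.J.Q counts as two
- amounts and yields of J.Q count X too
- for a step with 2 of a species take k times the square, and two of it per event
- given per volume of solution although it is solid: D, X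
- at the start none of D is in solution
- J means what is dissolved; the solid is not counted in it
- run time (flask): 80 min

* the J.Q and X together standing at 80 min, as a percentage of the D charged
* concentration of J in solution at 8.0 min, in percent of saturation
* the change that raises the amount of J.Q and X together at 80 min, in percent of the D charged most ("none" if none brings more than 2 percentage points) (eta / alpha / beta / gamma / none)
* amount of J.Q and X together at 80 min, in percent of the D charged, after beta

- eta: doubling the amount of Q, all else as stated
- alpha: doubling the solubility in step 4, all else as stated
- beta: doubling the dissolution coefficient of step 1, all else as stated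
- gamma: doubling the solubility in step 1, all else as stated

J.Q is made from J and Q and used by J, so c(J) cancels. I call the ratio c(J.Q)/c(Q) at which J.Q is made as fast as it is used the balance ratio, 0.102. Its inverse is the selectivity factor.

Q starts at 132 mM. Its pairing has a first half-life of 18.0 min, far shorter than 96 h for step 5, so I reckon Q by pairing. Pairing by itself leaves 24.3 mM at 80 min.

My first way puts J.Q at balance with that Q, which gives 7.50%.

My second way counts turnovers. While solid stands, c(J) sits near 13 mM, because k1 is much greater than the drain 0.0686 min⁻¹. With the start Q, that puts J at 97.0% of saturation, and I take this figure for 8.0 min too.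

One turnover of J.Q then takes 15.1 min. The 20.0 mM of D above saturation feeds a use of about k2·cs1·c(Q). I let the start value of Q stand in for the falling Q and the rising J.Q together. So the solid lasts 22.4 min, which is 1.48 turnovers.

By then Q is 58.9 mM. With J.Q at balance using J as fast as Q does, I reckon J to decay at about 0.0612 min⁻¹. So about 1.08 turnovers remain, while Q still falls 2.42-fold. With so few turnovers left, I doubt that J.Q follows this fall, so I hold the first way for the one that cheats.

I grant J.Q one turnover time after the solid. That is 37.5 min, where Q is 42.9 mM, and I commit to 13.2%, more than the first way. Doubling k1 lifts J to 98.5% of saturation, as dissolution stays far faster than the drain, so after beta I keep 13.2%. Alpha doubles the solubility in step 4. Balance at the Q of the solid's end stands at 6.00 mM, less than 12 mM, so I expect no X and no gain from alpha.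

The forecast gives 11.2% (10% to 12.5%), 97.1%, 11.2% after beta and eta as best, holding that “dissolution isn't limiting”.

The flask gives 11.6%, with J at 97.1% of saturation, 11.8% after beta, and eta as best, gaining 9.3 percentage points. The balance ratio on the Q standing at 80.0 min, 15.8% of its charge, gives 6.44%, so this flask's J.Q stands above balance, made at 0.555 of its use. For the neighbouring flask with 1.60 equiv of Q, my count has the solid last 56.0 min, and it reads Q one turnover time later, at 71.1 min. The balance ratio then gives 6.33%. That neighbouring flask ends at 5.25%.

The constants used here are made up; the result is computed.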